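All runs are simulated for an exercise; the scatter is artificial.

The rate constants are hidden, and a cheap stand-in for them is the oak run as it was read.

the same everywhere: left-handed substrate 0.050 M; right-handed substrate 0.050 M; free catalyst 3.7 mol%
- oak: reagent 4.2 equiv; run made earlier
- birch: reagent 6.6 equiv; run made earlier
- south: reagent 3.00 equiv; time 50 h
- south-west: reagent 3.00 equiv; time 15 h

| run | time / h | right-handed substrate / % | left-handed substrate / % | left-handed product / % |
|---|---|---|---|---|
| oak | 8.00 | 50 | 37 | 13 |
| oak | 15.0 | 48 | 32 | 20 |
| oak | 25.0 | 47 | 29 | 21 |
| oak | 30.0 | 49 | 28 | 25 |
| birch | 2.50 | 53 | 43 | 2 |
| birch | 6.00 | 50 | 36 | 11 |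
| birch | 12.0 | 47 | 32 | 19 |
| birch | 30.0 | 48 | 25 | 29 |

(each reading ± 1.5 percentage points)

- free catalyst is single-handed; left-handed substrate and right-handed substrate are mirror images of each other, charged as a racemate, each of them at the stated concentration
- the earlier runs were read with a standard deviation of 1.5 percentage points
- an excess is the difference of the two amounts in percent of their sum
- an excess is below zero if the other one leads

* the winner by excess of right-handed substrate over left-handed substrate among what is left of the two; "neither" if no more than 2 percentage points parts them (south / south-west / neither)
* excess of right-handed substrate over left-handed substrate among what is left of the two at the end, south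
* excess of right-handed substrate over left-handed substrate among what is left of the two at the end, south-west

The catalyst loading is the same in the oak run and in both new flasks, so its effect needs no estimate. Time needs none for south-west, since the oak run was read at 15.0 h, its very clock, but south runs to 50 h, later than any reading. The reagent differs, 3.00 equiv against 4.2 equiv, and this is the correction to compute. Scatter moves the south-west excess by about 2 percentage points.

The number to carry is the log gap of this kinetic resolution, the natural logarithm of right-handed over left-handed substrate, which reads 0.405 in the oak run at 15.0 h. Taken as proportional to reagent and to catalyst at a fixed clock, it becomes 0.290 for south-west, an excess of 14.4 %. The last oak reading, scaled the same way, gives 0.400, an excess of 19.7 %, which this reckoning takes as a floor for south, so south should win.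

The forecast also names south, with 24 % and 19 %, on the grounds of “the catalyst dying”. Its south-west value stands above this reckoning's.

The flask gives south, with 22.8 % for south and 14.3 % for south-west.

    reagent + free catalyst + left-handed substrate → free catalyst + left-handed product (k = 1.69 M⁻² min⁻¹)
    reagent + free catalyst + right-handed substrate → free catalyst + right-handed product (k = 0.0135 M⁻² min⁻¹)
    left-handed substrate ⇌ right-handed substrate (k = 1.09 × 10⁻⁴ min⁻¹)
    reagent ⇌ dormant form (K = 0.200, k = 6.75 × 10⁻⁵ min⁻¹)
    reagent + free catalyst → spent catalyst (k = 0.00300 M⁻¹ min⁻¹)

South-west stands below south because of its shorter time: given the time of south, it reaches 22.8 % instead of 14.3 %. Its end excess is a log gap of 0.288, against the 0.290 scaled from the oak reading. For the neighbour flask, south-west with 9.2 mol% of free catalyst, the same proportion multiplies the scaled gap by 2.49 to 0.720, an excess of 34.5 %, and its simulated result is 32.6 %.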